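## Structural features

The target is an isoflavone: a benzene ring A fused to a 4-pyranone (the chromen-4-one bicycle), with a second benzene ring B attached to C3 by a single bond. Ring A is substituted everywhere except C5, with a methoxy group on C6 and a free catechol on C7 and C8. Ring B carries a hydroxy group on C3' and methoxy groups on C4' and C5'. There is no stereocentre and no stereogenic axis, so the problem is one of regiochemistry and of keeping three phenols distinct from three methyl ethers. The catechol is the fragile part (easy oxidation to an ortho-quinone, especially in base), and the pyranone opens at C2 with hydroxide, so the free phenols should appear only in the last step. The real difficulty is the 1,2,3,4-tetraoxygenated ring A and the unambiguous placement of the carbonyl carbon next to it. The key step uses the fact that C4a is the only unsubstituted carbon ortho to the ring A oxygen that becomes O1, and that it lies para to the C7 oxygen: an acyl carbon tethered to that oxygen through O1–C2=C3 can bond nowhere else. Because the C7 oxygen is flanked on both sides and O1 is part of a vinylogous ester, ring A is only moderately nucleophilic and the acyl group needs real activation.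

## Logic of the disconnections

18 to 17. The three phenolic O–H bonds are traced back to O–isopropyl bonds. Isopropyl ethers survive base, peracid and anhydrous acid, and BCl3 can remove them while methyl ethers stay. The gain is that the catechol is masked through the whole route; the demand is a dealkylation that distinguishes secondary from methyl ethers.

17 to 15. The C4–C4a bond is cut, which opens the pyranone and leaves a carboxylic acid on an aryl vinyl ether. This turns the bicycle into two simple arenes joined by a three-atom chain. The forward step must acylate a moderately activated ring position without damaging the isopropyl ethers, and the carboxyl group must be cis to the aryloxy group, or able to become so.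

15 to 14. The carboxyl O–H is traced to a methyl ester, which carries the acid through the enolate chemistry that precedes it. The demand is an ester cleavage that does not expel the aryloxy group by conjugate addition.

14 to 13 and 5. The vinyl carbon–oxygen bond (C2–O1) is cut. This is the convergent point: 5 holds all of ring A and 13 holds ring B with C2, C3 and C4. The forward step needs the phenoxide to attack the β-carbon of the acrylate and not the sulfonyl sulfur.

13 to 12, then 12 to 10 and 11. The O–S bond is removed to reveal an enol, and the C2–C3 bond is then cut so that C2 comes from 11 as a formyl group. The gain is a plain arylacetic ester; the demand is a crossed Claisen condensation and control of enol geometry on sulfonylation.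

10 to 9, then 9 to 7 and 8. The bond between the benzylic carbon and the carboxyl carbon is cut, so the carboxyl carbon is supplied by 8 and the benzylic carbon is the former aldehyde carbon of 7. This is a two-step homologation that avoids cyanide; it demands condensation at an electron-rich aldehyde.

5 to 4 to 3, and 3 and 7 to 1, 6 and 2. The aryl C–O bond of 5 is traced to the aryl–CHO bond of 3 (oxidative exchange of carbon for oxygen), and the isopropyl ethers of 3 and 7 are cut to the commercial phenolic aldehydes 1 and 6 and to 2, of which 3 takes up two molecules and 7 one. All oxygen positions of both rings are bought, so no aromatic substitution is needed to set them.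

## Other disconnections considered

Alternative 1: The cut is C4a–C8a, so ring A is built from a squaric ester and not bought.
- Forward step: the racemic cyclobutenone A1 would come from addition of a ring B-bearing alkenyllithium to a dialkyl squarate and O-methylation of the tertiary alkoxide. On heating, 4π ring opening gives a dienylketene, 6π electrocyclisation forms C4a–C8a, and tautomerisation gives the phenol A2, a dioxolane-masked 2-hydroxydeoxybenzoin.
- In favour: every oxygen of ring A is placed by the four-membered ring, so regiochemistry is fixed by construction. No electrophilic substitution on a moderately nucleophilic arene is needed. The cascade is thermal and neutral, which suits isopropyl ethers better than an acidic acylation. On these three points it is the better plan.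
- Against: the alkenyl nucleophile with its ketal and ring B needs its own synthesis, a hindered tertiary alkoxide must be methylated, and the alkenyl group must rotate inward on ring opening. A2 still lacks C2 and the pyranone, so ketal hydrolysis, a formamide-acetal condensation and isopropyl cleavage follow: three steps after the key step against one here.
- Comparison: the deoxybenzoin endgame is as reliable as the chosen closure (equal). The mechanism is a pericyclic cascade in place of one polar bond formation. The count would be roughly 13 to 15 steps against 11, and the ring A pattern is available ready-made in 1, so the extra certainty costs too much.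

Alternative 2: The cut removes ring B (C2'–C3', C1'–C6', C3'–C4'), leaving the 3-ethynylchromone A3 and the diazoketone A4.
- Forward step: irradiation of A4 would trigger a Wolff rearrangement to a vinylketene bearing both methoxy groups. [2+2] addition to the alkyne of A3, 4π opening of the vinylcyclobutenone, 6π closure and tautomerisation would give the phenol A5, with the ketene carbon as C3'–OH.
- In favour: the ring B phenol appears free and already distinct from its methoxy neighbours, so ring B needs no protecting group. The last step is a hydrogenolysis of two benzyl ethers, which cannot touch a methyl ether. On both counts it is better than the chosen plan, and one step after the key step is equal. The regiochemistry is plausible, since the terminal alkyne carbon should bond to the ketene carbonyl carbon.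
- Against: this benzannulation works best with electron-rich alkynes (alkynyl ethers, ynamides), and the alkyne of A3 is a mediocre partner. The chromone absorbs light in the same region and can undergo [2+2] photochemistry at C2–C3. A4 is a sensitive, hazardous diazo compound. A3 needs a C-acetylated ring A phenol, iodination and a Sonogashira coupling, so the ring A acylation problem is moved, not removed.
- Comparison: a four-stage pericyclic cascade replaces one polar bond formation. The count would be about equal (10 to 12 steps), but the central step is much less secure.

Alternative 3: The cut is O1–C8a.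
- Forward step: the free catechol A6 would be oxidised at a carbon anode (two electrons, two protons) to its ortho-quinone. The enol oxygen of the hydroxymethylene ketone adds to C8a in a conjugate manner, and tautomerisation returns the catechol as the chromone A7, which then needs only hydrogenolysis of the ring B benzyl ether.
- In favour: the aryl C–O bond is made at a C–H position with current as the only reagent, and ring A carries no protecting group at the end. The polarity is reversed (ring A is the electrophile), so its modest nucleophilicity does not matter; on this point it is better. The product catechol sits on an electron-poor chromone and should resist further oxidation. The final hydrogenolysis is safer toward methyl ethers than BCl3 (better), and one step after the key step is equal.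
- Against: the tether reaches both carbons ortho to the acyl group, and both are electrophilic in the quinone (C8a is the vinylogous position of the C7 carbonyl, the other carbon its direct conjugate position). Closure at the other one would put O1 next to the methoxy-bearing carbon and give a regioisomeric chromone. Nothing in A6 clearly biases the quinone toward C8a, whereas in the chosen plan the rival ortho position is blocked. The acyl group of A6 sits para to the central oxygen of the trioxygenated unit, where direct acylation does not go, so the ketone must be built by addition and oxidation with catechol protection and release. An α-formyl ketone with a free catechol is prone to deformylation and air oxidation.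
- Comparison: the count would be comparable or somewhat higher (11 to 13 steps), and the regiochemical question is the deciding weakness.

Key step: step 10

Remark: the target has no stereocentre; the Z geometry written for 12 to 16 is the one with the carboxyl carbon and the enol oxygen cis, the only geometry that can close, and 8 and 9 are racemic at sulfur.

## Route

Step 1
Reactants: 1 2,3-dihydroxy-4-methoxybenzaldehyde; 2 2-bromopropane
Product: 3 2,3-diisopropoxy-4-methoxybenzaldehyde
Conditions: 2-bromopropane (excess), K2CO3, DMF, 80 °C
Reagents that add atoms: 2-bromopropane (second equivalent), CC(C)Br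
Why: Double Williamson etherification in which each of the two phenols takes up one molecule of the bromide, so two molecules of 2 are built into 3. Carbonate in DMF at 80 °C should overcome the hydrogen bond of the 2-hydroxy group to the aldehyde, and the excess of the secondary bromide offsets its loss by elimination.

Step 2
Reactants: 3 2,3-diisopropoxy-4-methoxybenzaldehyde
Product: 5 2,3-diisopropoxy-4-methoxyphenol, via aryl formate 4 (not isolated)
Conditions: mCPBA, CH2Cl2, 0 °C to rt; aq. NaHCO3 wash; then K2CO3 (cat.), MeOH, rt, under argon
Reagents that add atoms: mCPBA (3-chloroperbenzoic acid), OOC(=O)c1cccc(Cl)c1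
Why: Baeyer–Villiger oxidation of an electron-rich benzaldehyde (Dakin-type): the aryl group with ortho and para alkoxy donors migrates in preference to hydride and gives formate 4, which mild methanolysis cleaves to the phenol. The alkyl ethers are inert to peracid and carbonate.

Step 3
Reactants: 6 3-hydroxy-4,5-dimethoxybenzaldehyde; 2 2-bromopropane
Product: 7 3-isopropoxy-4,5-dimethoxybenzaldehyde
Conditions: K2CO3, DMF, 80 °C
Reagents that add atoms: none
Why: Williamson etherification of the single phenol with one molecule of the bromide; the aldehyde and methyl ethers are unaffected.

Step 4
Reactants: 7 3-isopropoxy-4,5-dimethoxybenzaldehyde; 8 methyl (methylthio)methyl sulfoxide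
Product: 9 (E)-1-isopropoxy-2,3-dimethoxy-5-[2-(methylsulfinyl)-2-(methylthio)ethenyl]benzene
Conditions: benzyltrimethylammonium hydroxide (40% in MeOH, cat.), THF, reflux
Reagents that add atoms: none
Why: Knoevenagel-type condensation of the acidic methylene of the dithioacetal S-oxide with the aldehyde, a standard one-carbon homologation of aromatic aldehydes. The alkene is expected mainly as the E isomer; its geometry and the sulfur configuration are erased in step 5.

Step 5
Reactants: 9 (E)-1-isopropoxy-2,3-dimethoxy-5-[2-(methylsulfinyl)-2-(methylthio)ethenyl]benzene
Product: 10 methyl 2-(3-isopropoxy-4,5-dimethoxyphenyl)acetate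
Conditions: dry HCl, MeOH, rt
Reagents that add atoms: methanol, CO
Why: Acid-mediated methanolysis of a ketene dithioacetal S-oxide (Pummerer-type): protonation at the benzylic carbon, addition of methanol and loss of both sulfur groups as the disulfide leave the arylacetic ester. Aryl ethers tolerate HCl in methanol at room temperature.

Step 6
Reactants: 10 methyl 2-(3-isopropoxy-4,5-dimethoxyphenyl)acetate; 11 methyl formate
Product: 12 methyl (Z)-3-hydroxy-2-(3-isopropoxy-4,5-dimethoxyphenyl)acrylate
Conditions: NaH, THF, 0 °C to rt; then aq. HCl, 0 °C
Reagents that add atoms: none
Why: Crossed Claisen condensation: the ester enolate is formylated by the formate and the product is drained as its sodium enolate. Acidification should give the hydrogen-bonded Z enol.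

Step 7
Reactants: 12 methyl (Z)-3-hydroxy-2-(3-isopropoxy-4,5-dimethoxyphenyl)acrylate
Product: 13 methyl (Z)-2-(3-isopropoxy-4,5-dimethoxyphenyl)-3-(tosyloxy)acrylate
Conditions: TsCl, TMEDA, LiCl, MeCN, 0 °C
Reagents that add atoms: p-toluenesulfonyl chloride (TsCl), Cc1ccc(S(Cl)(=O)=O)cc1
Why: O-Sulfonylation of the lithium-chelated enolate; chelation between the enolate oxygen and the ester carbonyl holds the two oxygens cis, so the Z enol tosylate is expected.

Step 8
Reactants: 13 methyl (Z)-2-(3-isopropoxy-4,5-dimethoxyphenyl)-3-(tosyloxy)acrylate; 5 2,3-diisopropoxy-4-methoxyphenol
Product: 14 methyl (Z)-3-(2,3-diisopropoxy-4-methoxyphenoxy)-2-(3-isopropoxy-4,5-dimethoxyphenyl)acrylate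
Conditions: Cs2CO3, MeCN, rt, under argon
Reagents that add atoms: none
Why: Nucleophilic vinylic substitution by addition–elimination: the phenoxide adds to the β-carbon of the acrylate and tosylate leaves from the ester enolate, normally with retention, as in the substitution of 4-tosyloxycoumarins by phenoxides. Any E isomer is carried on, because step 10 is stereoconvergent.

Step 9
Reactants: 14 methyl (Z)-3-(2,3-diisopropoxy-4-methoxyphenoxy)-2-(3-isopropoxy-4,5-dimethoxyphenyl)acrylate
Product: 15 (Z)-3-(2,3-diisopropoxy-4-methoxyphenoxy)-2-(3-isopropoxy-4,5-dimethoxyphenyl)acrylic acid
Conditions: LiOH·H2O, THF/MeOH/H2O, rt; then dilute HCl to pH 3, 0 °C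
Reagents that add atoms: lithium hydroxide, [Li+].[OH-]
Why: Saponification of the methyl ester at room temperature, before any chromone exists; the aryl ethers are inert, and cold, brief acidification protects the enol ether from hydrolysis.

Step 10
Reactants: 15 (Z)-3-(2,3-diisopropoxy-4-methoxyphenoxy)-2-(3-isopropoxy-4,5-dimethoxyphenyl)acrylic acid
Product: 17 7,8-diisopropoxy-3-(3-isopropoxy-4,5-dimethoxyphenyl)-6-methoxy-4H-chromen-4-one, via mixed trifluoroacetic anhydride 16 (not isolated)
Conditions: TFAA, CH2Cl2 (0.05 M), 0 °C to rt
Reagents that add atoms: none
Why: TFAA converts the acid into mixed anhydride 16, which ionises to a β-aryloxy acylium ion; this ion is a hybrid with an oxocarbenium–ketene form in which the former C=C bond is single, so any E material rotates into the Z geometry that can close. The acyl carbon then attacks C4a of ring A in an intramolecular electrophilic aromatic substitution, and loss of the proton restores aromaticity and completes the pyranone. The closest known reaction type is the cyclodehydration of 3-aryloxyacrylic acids to chromones (and of 3-aryloxypropanoic acids to chromanones) by intramolecular Friedel–Crafts acylation. The single ring formed is six-membered and closes by bonding of C4a to the acyl carbon with the C=O bond left outside the ring (exo with respect to the carbonyl), the other five ring atoms being already linked. No stereocentre is created. Regioselectivity is secured by the substrate: the tether reaches only the two carbons ortho to the ether oxygen, one of which bears an isopropoxy group, so C4a is the sole site, activated by O1 (ortho) and the C7 oxygen (para). Acylation of the electron-rich ring B of a second molecule is suppressed kinetically by the intramolecular six-membered closure at moderate dilution. The isopropyl and methyl ethers tolerate TFAA and the trifluoroacetic acid it releases, which is why this activation is preferred to hot P2O5 in MeSO3H.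

Step 11
Reactants: 17 7,8-diisopropoxy-3-(3-isopropoxy-4,5-dimethoxyphenyl)-6-methoxy-4H-chromen-4-one
Product: 18 7,8-dihydroxy-3-(3-hydroxy-4,5-dimethoxyphenyl)-6-methoxy-4H-chromen-4-one
Conditions: BCl3 (1 M in CH2Cl2, excess), CH2Cl2, −78 to 0 °C; then H2O, 0 °C
Reagents that add atoms: none
Why: Lewis-acid ether dealkylation: BCl3 coordinates each ether oxygen and chloride removes the alkyl group best able to carry positive charge, so the secondary isopropyl ethers cleave at low temperature while the methyl ethers, none of which is peri to the carbonyl, remain. Keeping the mixture at or below 0 °C and quenching cold protects the methyl ethers at C6 and C4'.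

## Compound list

1 | 2,3-dihydroxy-4-methoxybenzaldehyde | COc1ccc(C=O)c(O)c1O | starting material
2 | 2-bromopropane | CC(C)Br | starting material
3 | 2,3-diisopropoxy-4-methoxybenzaldehyde | COc1ccc(C=O)c(OC(C)C)c1OC(C)C | intermediate
4 | 2,3-diisopropoxy-4-methoxyphenyl formate | COc1ccc(OC=O)c(OC(C)C)c1OC(C)C | intermediate
5 | 2,3-diisopropoxy-4-methoxyphenol | COc1ccc(O)c(OC(C)C)c1OC(C)C | intermediate
6 | 3-hydroxy-4,5-dimethoxybenzaldehyde | COc1cc(C=O)cc(O)c1OC | starting material
7 | 3-isopropoxy-4,5-dimethoxybenzaldehyde | COc1cc(C=O)cc(OC(C)C)c1OC | intermediate
8 | methyl (methylthio)methyl sulfoxide (racemic) | CS(=O)CSC | starting material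
9 | (E)-1-isopropoxy-2,3-dimethoxy-5-[2-(methylsulfinyl)-2-(methylthio)ethenyl]benzene (racemic at sulfur) | COc1cc(/C=C(\SC)S(C)=O)cc(OC(C)C)c1OC | intermediate
10 | methyl 2-(3-isopropoxy-4,5-dimethoxyphenyl)acetate | COC(=O)Cc1cc(OC(C)C)c(OC)c(OC)c1 | intermediate
11 | methyl formate | COC=O | starting material
12 | methyl (Z)-3-hydroxy-2-(3-isopropoxy-4,5-dimethoxyphenyl)acrylate | COC(=O)/C(=C\O)c1cc(OC(C)C)c(OC)c(OC)c1 | intermediate
13 | methyl (Z)-2-(3-isopropoxy-4,5-dimethoxyphenyl)-3-(tosyloxy)acrylate | COC(=O)/C(=C\OS(=O)(=O)c1ccc(C)cc1)c1cc(OC(C)C)c(OC)c(OC)c1 | intermediate
14 | methyl (Z)-3-(2,3-diisopropoxy-4-methoxyphenoxy)-2-(3-isopropoxy-4,5-dimethoxyphenyl)acrylate | COC(=O)/C(=C\Oc1ccc(OC)c(OC(C)C)c1OC(C)C)c1cc(OC(C)C)c(OC)c(OC)c1 | intermediate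
15 | (Z)-3-(2,3-diisopropoxy-4-methoxyphenoxy)-2-(3-isopropoxy-4,5-dimethoxyphenyl)acrylic acid | OC(=O)/C(=C\Oc1ccc(OC)c(OC(C)C)c1OC(C)C)c1cc(OC(C)C)c(OC)c(OC)c1 | intermediate
16 | (Z)-3-(2,3-diisopropoxy-4-methoxyphenoxy)-2-(3-isopropoxy-4,5-dimethoxyphenyl)acrylic trifluoroacetic anhydride | FC(F)(F)C(=O)OC(=O)/C(=C\Oc1ccc(OC)c(OC(C)C)c1OC(C)C)c1cc(OC(C)C)c(OC)c(OC)c1 | intermediate
17 | 7,8-diisopropoxy-3-(3-isopropoxy-4,5-dimethoxyphenyl)-6-methoxy-4H-chromen-4-one | COc1cc2c(=O)c(-c3cc(OC(C)C)c(OC)c(OC)c3)coc2c(OC(C)C)c1OC(C)C | intermediate
18 | 7,8-dihydroxy-3-(3-hydroxy-4,5-dimethoxyphenyl)-6-methoxy-4H-chromen-4-one | COc1cc2c(=O)c(-c3cc(O)c(OC)c(OC)c3)coc2c(O)c1O | target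

## Step count and least certain steps

Total step count: 11. Longest linear sequence: 9 steps (steps 3 to 11, from 6); the ring A branch (steps 1 and 2) joins at step 8.

Step 10 (key step). The most likely failure is slow ring closure. The acylium ion is stabilised by the β-oxygen, and C4a is activated only by a vinylogous-ester oxygen and a twisted, flanked C7 oxygen. The mixed anhydride could then acylate ring B of another molecule, and more forcing acid (P2O5 in MeSO3H) could strip isopropyl groups. The fallback abandons the aryl vinyl ether and forms the same C4–C4a bond on the free phenol, whose oxygen donates fully, with a non-stabilised acyl donor. It sets out from 10 and 5 and returns at 17. Ester 10 is saponified (LiOH, THF/H2O) to 2-(3-isopropoxy-4,5-dimethoxyphenyl)acetic acid F1. F1 and 5 in BF3·OEt2 at 70 °C should give, by ortho-acylation at the single free ortho carbon (Fries-type, through the boron chelate), 1-(2-hydroxy-3,4-diisopropoxy-5-methoxyphenyl)-2-(3-isopropoxy-4,5-dimethoxyphenyl)ethan-1-one F2. N,N-Dimethylformamide dimethyl acetal in toluene at 90 °C converts F2 into (E)-3-(dimethylamino)-1-(2-hydroxy-3,4-diisopropoxy-5-methoxyphenyl)-2-(3-isopropoxy-4,5-dimethoxyphenyl)prop-2-en-1-one F3, which closes in the same flask, with loss of dimethylamine, to 17.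

Step 8. The phenoxide may attack the sulfonyl sulfur in place of the β-carbon, transferring the tosyl group to 5 and returning the enolate of 12; the hindered ortho-isopropoxy group of 5 makes carbon attack slower. Erosion of alkene geometry is harmless. The fallback changes the electrophile class to one with no second electrophilic centre. It sets out from 12 and returns at 14. The chloroiminium salt from (COCl)2 and DMF in CH2Cl2 at 0 °C should convert the enol into methyl (Z)-3-chloro-2-(3-isopropoxy-4,5-dimethoxyphenyl)acrylate F4, and F4 with 5 and Cs2CO3 in MeCN gives 14 by the same addition–elimination.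

Step 9. Hydroxide may add to the β-carbon of the push–pull acrylate and expel the phenoxide of 5 (loss of the aryloxy group), because the ester carbonyl is deactivated by the enol ether and hindered by the α-aryl group. The fallback moves the site of attack away from the acrylate altogether: dealkylative cleavage with LiI in refluxing EtOAc, in which iodide attacks the ester methyl carbon. It sets out from 14 and returns at 15 after cold acidification, and makes no new compound (F0).

Step 11. Chelation-assisted loss of a methyl ether next to a newly formed boron phenoxide (C6 or C4') may accompany isopropyl cleavage if the mixture warms or stands. The fallback replaces Lewis-acid coordination by a Brønsted-acid fragmentation that only a secondary alkyl group can undergo: TfOH in CF3CO2H with pentamethylbenzene as cation trap, 0 °C. It sets out from 17 and returns at 18, and makes no new compound (F0).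

## Further compounds

F1 | step 10 | 2-(3-isopropoxy-4,5-dimethoxyphenyl)acetic acid | OC(=O)Cc1cc(OC(C)C)c(OC)c(OC)c1
F2 | step 10 | 1-(2-hydroxy-3,4-diisopropoxy-5-methoxyphenyl)-2-(3-isopropoxy-4,5-dimethoxyphenyl)ethan-1-one | COc1cc(C(=O)Cc2cc(OC(C)C)c(OC)c(OC)c2)c(O)c(OC(C)C)c1OC(C)C
F3 | step 10 | (E)-3-(dimethylamino)-1-(2-hydroxy-3,4-diisopropoxy-5-methoxyphenyl)-2-(3-isopropoxy-4,5-dimethoxyphenyl)prop-2-en-1-one | COc1cc(C(=O)/C(=C/N(C)C)c2cc(OC(C)C)c(OC)c(OC)c2)c(O)c(OC(C)C)c1OC(C)C
F4 | step 8 | methyl (Z)-3-chloro-2-(3-isopropoxy-4,5-dimethoxyphenyl)acrylate | COC(=O)/C(=C\Cl)c1cc(OC(C)C)c(OC)c(OC)c1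
F0 | step 9 | none | none
F0 | step 11 | none | none
A1 | alternative 1 | 4-{(E)-2-[2-(3-isopropoxy-4,5-dimethoxybenzyl)-1,3-dioxolan-2-yl]ethenyl}-2,3-diisopropoxy-4-methoxycyclobut-2-en-1-one (racemic) | COC1(/C=C/C2(Cc3cc(OC(C)C)c(OC)c(OC)c3)OCCO2)C(=O)C(OC(C)C)=C1OC(C)C
A2 | alternative 1 | 2-[2-(3-isopropoxy-4,5-dimethoxybenzyl)-1,3-dioxolan-2-yl]-5,6-diisopropoxy-4-methoxyphenol | CC(C)Oc1c(O)c(C2(Cc3cc(OC(C)C)c(OC)c(OC)c3)OCCO2)cc(OC)c1OC(C)C
A3 | alternative 2 | 7,8-bis(benzyloxy)-3-ethynyl-6-methoxy-4H-chromen-4-one | COc1cc2c(=O)c(C#C)coc2c(OCc2ccccc2)c1OCc1ccccc1
A4 | alternative 2 | (Z)-1-diazo-3,4-dimethoxybut-3-en-2-one | CO/C=C(OC)/C(=O)C=[N+]=[N-]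
A5 | alternative 2 | 7,8-bis(benzyloxy)-3-(3-hydroxy-4,5-dimethoxyphenyl)-6-methoxy-4H-chromen-4-one | COc1cc2c(=O)c(-c3cc(O)c(OC)c(OC)c3)coc2c(OCc2ccccc2)c1OCc1ccccc1
A6 | alternative 3 | (Z)-2-[3-(benzyloxy)-4,5-dimethoxyphenyl]-1-(3,4-dihydroxy-5-methoxyphenyl)-3-hydroxyprop-2-en-1-one | COc1cc(C(=O)/C(=C\O)c2cc(OCc3ccccc3)c(OC)c(OC)c2)cc(O)c1O
A7 | alternative 3 | 3-[3-(benzyloxy)-4,5-dimethoxyphenyl]-7,8-dihydroxy-6-methoxy-4H-chromen-4-one | COc1cc2c(=O)c(-c3cc(OCc4ccccc4)c(OC)c(OC)c3)coc2c(O)c1O
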